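## The problem

Target 13 is an achiral isoflavone. It is a 4H-chromen-4-one (benzo ring A fused to pyranone ring C) with a 4-methoxyphenyl group (ring B) at C3, a methoxy group at C8 and a 3-methylbut-2-enyl (prenyl) ether at O7. It has no stereocentre and no stereogenic alkene, since the open-chain alkene ends in two methyl groups, so the task is one of connectivity and regiochemistry, not stereocontrol. Ring A carries three neighbouring oxygens (O1, O8, O7). O1 and O7 come from the two equivalent hydroxyls of symmetric 2-methoxyresorcinol 1 and must be told apart, and of the three alkyl ethers only the one at O7 may become prenyl. The prenyl aryl ether is the fragile group: it ionises to an allyl cation in strong protic or Lewis acid, and its alkene is open to electrophiles, oxidants and hydrogenation. It therefore has to be introduced after all acidic and redox steps. The pyranone is a vinylogous ester that hard nucleophiles open at C2, so basic steps after ring closure are limited to mild carbonate conditions. The feature that invites the key step lies in ring A: C4a is ortho to O1 and para to O7, and the other carbon ortho to O1 (C8) is blocked by methoxy. A carboxyl group tethered through O1–C2=C3 can therefore reach only one ring carbon, and that carbon is the best activated one.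

## Retrosynthesis

**O7–CH2 bond.** Target 13 is cut into phenol 11 and prenyl bromide 12. Carrying the prenyl group further back is excluded because it would meet the acid of the ring closure and the Lewis acid of the deprotection. Phenol 11 is five carbons smaller, holds no acid-sensitive group and has a single hydroxyl, so the forward alkylation has no site problem. The forward step must be an SN2 attack at the primary allylic carbon under carbonate base that leaves the pyranone closed.

**O7 protecting group.** Phenol 11 is traced to isopropyl ether 10. The group at O7 must pass through a strongly acidic, dehydrating medium and then be removed beside two methyl ethers. A benzyl ether would be lost or would migrate in that acid. A free phenol would be O-acylated by the activated acid of a second molecule. A secondary alkyl ether tolerates protic acid and is cleaved by a boron trihalide far faster than a methyl ether. The forward step asks only for that selectivity.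

**C4–C4a bond.** Chromone 10 is cut at the bond between the carbonyl carbon and ring A, giving the Z-configured 3-aryloxy-2-arylacrylic acid 9. This removes ring C and leaves an open chain in which O1–C2=C3, ring B and the carboxyl carbon are already in place. The neighbouring cuts through O1–C2 or C2–C3 lead to a deoxybenzoin-type ketone followed by one-carbon insertion. That classical sequence is short, but it makes the same C4–C4a bond first and intermolecularly, on an unprotected resorcinol in hot Lewis acid. A cut at C3–C1′ would add a halogenation and a cross-coupling for a ring B that comes with ester 4 at no extra cost. In the chosen cut the tether fixes the site, and closure to a coumarin is impossible because O1 is already bound to C2. The forward reaction must acylate C6 of the phenoxy ring in acid strong enough to activate a push–pull acid and mild enough to spare the isopropyl ether.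

**Alkene geometry and carboxyl group.** Acid 9 has carboxyl and aryloxy cis, which is the less stable arrangement for a 2-aryl-3-alkoxyacrylate. The compound expected on isolation is the E acid 8, which must isomerise to 9 in the acidic medium of the ring closure. Acid 8 comes from methyl ester 7 by saponification. The forward hydrolysis must attack the ester carbonyl and not C3 of the vinylogous carbonate.

**O1–C2 bond.** Ester 7 is cut at the vinyl ether bond into phenol 3 and enol tosylate 6. This is the convergent step: it joins ring A to the three-carbon unit that carries ring B, and it turns one of the two equivalent oxygens of the resorcinol into O1. The forward reaction is an addition–elimination at an ester-activated vinylic carbon, with the phenoxide attacking carbon and not sulfur.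

**C2–C3 bond.** Tosylate 6 comes from enol 5 by O-sulfonylation, and 5 from methyl 4-methoxyphenylacetate 4 by C-formylation with a formate ester. Ester 4 is a commodity that already holds ring B, C3 and C4. The forward reaction is a crossed Claisen condensation with a non-enolisable partner.

**O7–isopropyl bond.** Phenol 3 is cut into 2-methoxyresorcinol 1 and 2-bromopropane 2. The diol is symmetric, so the only issue is mono- against bis-alkylation, handled by an excess of the cheap diol and an acid–base separation.

## Roads not taken

**Alternative 1:** This road cuts C4a–C4, C4–C3 and O1–C2 at once, leading back to iodophenol A2, carbon monoxide and vinylboronic acid A3. In the forward sense PdCl2(dppf) (divalent palladium, reduced in the flask to zerovalent palladium) effects a carbonylative Suzuki coupling to an aryl α-arylvinyl ketone. The phenoxide then adds to the enone terminus and gives racemic isoflavanone A1.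
- Merits: three bonds form in one operation under basic conditions, and the road is more convergent and probably one or two steps shorter than the chosen plan.
- Weak points: A1 is at the wrong oxidation level, so a stereocentre is made only to be erased by a later dehydrogenation across C2–C3. A2 needs iodination ortho to the hydroxyl and para to the benzyloxy group, while the position para to the hydroxyl competes, so its regiochemistry is not secured by structure. Direct (non-carbonylative) coupling and protodeboronation of A3 compete with CO insertion. Zerovalent palladium would ionise a prenyl aryl ether, so a benzyl group and its removal are still needed.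
- Comparison: against the shorter count the chosen plan sets a ring closure whose site is fixed by the substitution pattern, the correct oxidation level straight from the key step, and no precious metal or toxic gas.

**Alternative 2:** This road cuts C4–C4a and O1–C2 with ring A held as a cyclohexenone. The kinetic α′ lithium enolate of vinylogous ester A5 (formed with LDA) is C-acylated by the β-methoxyacrylic Weinreb amide A6. On acid quench the enol oxygen displaces methoxide from the acrylate terminus and gives dihydrochromenone A4.
- Merits: the site of C-acylation is set by the enolate, and the ring closes without strong acid.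
- Weak points: ring A of the target is an ordinary trioxygenated benzene that can be bought, so building it as a carbocycle and aromatising it late is a detour. A5 must itself be made. O-acylation and γ-deprotonation compete. A6 is a vinylogous carbamate, a sluggish acyl acceptor that is also open to conjugate attack. A4 still needs dehydrogenation, debenzylation and prenylation.
- Comparison: this road is longer than the chosen plan and offers only the mildness of its ring closure, which the chosen plan does not need because its acid-sensitive group arrives last.

**Alternative 3:** This road cuts C3–C1′ and O1–C2 and leads back to 2′-hydroxychalcone A8, available by Claisen–Schmidt condensation of the matching acetophenone with the ring B aldehyde. Tl(NO3)3 (trivalent thallium) in methanol induces the 1,2-shift of ring B to the α-carbon. Aqueous HCl then closes ring C on the acetal carbon and gives benzyl-protected isoflavone A7.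
- Merits: the road is biomimetic and about two steps shorter than the chosen plan, and the electron-rich 4-methoxyphenyl ring is a good migrating group, so the rearrangement suits this target.
- Weak points: a full equivalent of a highly toxic thallium salt is consumed. Aurone formation and plain solvent addition to the enone compete with the aryl shift. The oxidant rules out the prenyl alkene, so a benzyl ether and its removal remain.
- Comparison: on step count this road is better. The chosen plan sets against it freedom from thallium, bulk reagents throughout, and a ring closure that cannot partition between product types.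

Key step: step 6

Assumption: tosylate 6, ester 7 and acid 8 are drawn as the E isomers expected from amine-base tosylation and from the thermodynamic preference of 2-aryl-3-alkoxyacrylates. Any Z isomer present would be carried along, because step 6 equilibrates the alkene.

## Route

Step 1
Reactants: 1 2-methoxybenzene-1,3-diol (2-methoxyresorcinol, used in excess); 2 2-bromopropane
Product: 3 2-methoxy-3-(propan-2-yloxy)phenol
Conditions: K2CO3, DMF, 60 °C (diol 2.5 equiv relative to bromide)
Reagents that add atoms: none
Why: Williamson etherification (SN2 of the phenoxide on the secondary bromide); the excess of symmetric diol biases the statistical mixture towards the mono-ether, and the neutral bis-ether and the water-soluble diol are removed by acid–base extraction.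

Step 2
Reactants: 4 methyl 2-(4-methoxyphenyl)acetate
Product: 5 methyl (Z)-3-hydroxy-2-(4-methoxyphenyl)prop-2-enoate (hydrogen-bonded enol form of the α-formyl ester)
Conditions: NaH, HCO2Me, THF, 0 °C → rt; then 1 M HCl
Reagents that add atoms: methyl formate, COC=O
Why: Crossed Claisen condensation (C-formylation of the ester enolate); methyl formate has no α-hydrogen and is used in excess, and the product is drawn out of the equilibrium as its sodium enolate.

Step 3
Reactants: 5 methyl (Z)-3-hydroxy-2-(4-methoxyphenyl)prop-2-enoate
Product: 6 methyl (E)-2-(4-methoxyphenyl)-3-[(4-methylphenyl)sulfonyloxy]prop-2-enoate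
Conditions: TsCl, Et3N, N-methylimidazole (cat.), CH2Cl2, 0 °C
Reagents that add atoms: 4-methylbenzenesulfonyl chloride, Cc1ccc(cc1)S(=O)(=O)Cl
Why: O-sulfonylation of the enol to an enol tosylate; with an amine base the non-chelated enolate should react mainly with the sulfonyloxy group trans to the ester, and the geometry is not critical later.

Step 4
Reactants: 3 2-methoxy-3-(propan-2-yloxy)phenol; 6 methyl (E)-2-(4-methoxyphenyl)-3-[(4-methylphenyl)sulfonyloxy]prop-2-enoate
Product: 7 methyl (E)-3-[2-methoxy-3-(propan-2-yloxy)phenoxy]-2-(4-methoxyphenyl)prop-2-enoate
Conditions: K2CO3, DMF, rt → 40 °C
Reagents that add atoms: none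
Why: Nucleophilic vinylic substitution by addition–elimination: the phenoxide adds to the ester-activated C3 and the ester enolate expels tosylate; retention and thermodynamic preference both point to the E isomer.

Step 5
Reactants: 7 methyl (E)-3-[2-methoxy-3-(propan-2-yloxy)phenoxy]-2-(4-methoxyphenyl)prop-2-enoate
Product: 8 (E)-3-[2-methoxy-3-(propan-2-yloxy)phenoxy]-2-(4-methoxyphenyl)prop-2-enoic acid
Conditions: LiOH·H2O, THF–MeOH–H2O, rt; then 1 M HCl, 0 °C
Reagents that add atoms: lithium hydroxide, [Li+].[OH-]
Why: Ester saponification by acyl–oxygen cleavage; the carboxylate, once formed, deactivates the acrylate towards conjugate attack, and cold, brief acidification spares the vinyl ether.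

Step 6
Reactants: 8 (E)-3-[2-methoxy-3-(propan-2-yloxy)phenoxy]-2-(4-methoxyphenyl)prop-2-enoic acid
Product: 10 8-methoxy-3-(4-methoxyphenyl)-7-(propan-2-yloxy)-4H-chromen-4-one, via Z-acrylic acid 9 (not isolated)
Conditions: P2O5–MeSO3H (1:10 w/w), 25 → 40 °C; then ice–water
Reagents that add atoms: none
Why: This is an intramolecular Friedel–Crafts acylation of a β-aryloxyacrylic acid, the ring closure known from the Ruhemann chromone synthesis. The medium converts the acid into a mixed anhydride or acylium ion, and reversible protonation of the enol ether at C2 together with the single-bond character of C2–C3 in the O-protonated and acylium forms lets the E acid 8 equilibrate with the Z acid 9, in which the carboxyl group is cis to the aryloxy group. Only the Z form can reach ring A, and it is drained irreversibly: the acyl carbon attacks C6 of the phenoxy ring, and the Wheland intermediate loses a proton to give the aromatic pyranone. Ring C is thereby closed at C4–C4a by electrophilic aromatic substitution in a six-membered exo closure at the acyl carbon. No stereocentre is formed. The step needs site selectivity on ring A and intramolecular attack in preference to acylation of ring B of a second molecule. Of the two carbons ortho to O1 one bears the methoxy group and the free one is para to the isopropoxy donor, so the only possible site is also the most nucleophilic, and the six-membered transition state should outrun the bimolecular path. Because O1–C2 already exists a 3-arylcoumarin cannot form, and the isopropyl ether, unlike a prenyl ether, is expected to stand methanesulfonic acid at this temperature.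

Step 7
Reactants: 10 8-methoxy-3-(4-methoxyphenyl)-7-(propan-2-yloxy)-4H-chromen-4-one
Product: 11 7-hydroxy-8-methoxy-3-(4-methoxyphenyl)-4H-chromen-4-one
Conditions: BCl3 (1 M in CH2Cl2), CH2Cl2, −78 → 0 °C; then H2O
Reagents that add atoms: none
Why: Lewis acid dealkylation of an aryl ether: BCl3 binds the ether oxygen and the secondary isopropyl group leaves as 2-chloropropane far faster than a methyl group, which without an ortho or peri carbonyl should not be cleaved at 0 °C.

Step 8
Reactants: 11 7-hydroxy-8-methoxy-3-(4-methoxyphenyl)-4H-chromen-4-one; 12 1-bromo-3-methylbut-2-ene (prenyl bromide)
Product: 13 8-methoxy-3-(4-methoxyphenyl)-7-[(3-methylbut-2-en-1-yl)oxy]-4H-chromen-4-one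
Conditions: K2CO3, acetone, reflux
Reagents that add atoms: none
Why: Williamson etherification: the 7-hydroxyl is para to the pyranone carbonyl and therefore acidic, and its phenoxide attacks the primary allylic bromide by SN2 at the CH2 terminus; carbonate in acetone does not open the pyranone.

## Compound list

1 | 2-methoxybenzene-1,3-diol (2-methoxyresorcinol) | COc1c(O)cccc1O | starting material
2 | 2-bromopropane | CC(C)Br | starting material
3 | 2-methoxy-3-(propan-2-yloxy)phenol | COc1c(O)cccc1OC(C)C | intermediate
4 | methyl 2-(4-methoxyphenyl)acetate | COC(=O)Cc1ccc(OC)cc1 | starting material
5 | methyl (Z)-3-hydroxy-2-(4-methoxyphenyl)prop-2-enoate | COC(=O)/C(=C\O)c1ccc(OC)cc1 | intermediate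
6 | methyl (E)-2-(4-methoxyphenyl)-3-[(4-methylphenyl)sulfonyloxy]prop-2-enoate | COC(=O)/C(=C/OS(=O)(=O)c1ccc(C)cc1)c1ccc(OC)cc1 | intermediate
7 | methyl (E)-3-[2-methoxy-3-(propan-2-yloxy)phenoxy]-2-(4-methoxyphenyl)prop-2-enoate | COC(=O)/C(=C/Oc1cccc(OC(C)C)c1OC)c1ccc(OC)cc1 | intermediate
8 | (E)-3-[2-methoxy-3-(propan-2-yloxy)phenoxy]-2-(4-methoxyphenyl)prop-2-enoic acid | OC(=O)/C(=C/Oc1cccc(OC(C)C)c1OC)c1ccc(OC)cc1 | intermediate
9 | (Z)-3-[2-methoxy-3-(propan-2-yloxy)phenoxy]-2-(4-methoxyphenyl)prop-2-enoic acid | COc1ccc(/C(C(=O)O)=C/Oc2cccc(OC(C)C)c2OC)cc1 | intermediate (formed in the flask in step 6, not isolated)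
10 | 8-methoxy-3-(4-methoxyphenyl)-7-(propan-2-yloxy)-4H-chromen-4-one | COc1ccc(-c2coc3c(OC)c(OC(C)C)ccc3c2=O)cc1 | intermediate
11 | 7-hydroxy-8-methoxy-3-(4-methoxyphenyl)-4H-chromen-4-one | COc1ccc(-c2coc3c(OC)c(O)ccc3c2=O)cc1 | intermediate
12 | 1-bromo-3-methylbut-2-ene (prenyl bromide) | CC(C)=CCBr | starting material
13 | 8-methoxy-3-(4-methoxyphenyl)-7-[(3-methylbut-2-en-1-yl)oxy]-4H-chromen-4-one | COc1ccc(-c2coc3c(OC)c(OCC=C(C)C)ccc3c2=O)cc1 | target

## Step count and risks

Total step count: 8. Longest linear sequence: 7 steps (steps 2 to 8, from ester 4 to target 13). The ring A branch (step 1) joins at step 4.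

**Step 6 (key step).** The activated acid is a vinylogous carbonate-type cation stabilised by O1, and O1 in turn donates less into ring A. If closure is slow, three processes could take over: incomplete E-to-Z isomerisation, bimolecular acylation of ring B, and acid-induced loss of the isopropyl group followed by C-alkylation of ring A. The fallback keeps the C4–C4a bond formation but removes the push–pull alkene first. It sets out from acid 8. Hydrogenation (H2, Pd/C, that is palladium metal on carbon, in EtOAc) should give racemic 3-[2-methoxy-3-(propan-2-yloxy)phenoxy]-2-(4-methoxyphenyl)propanoic acid F1. In F1, O1 is an ordinary aryl ether donor, the acylium ion is not stabilised and no alkene geometry has to be met. Friedel–Crafts closure of F1 in P2O5–MeSO3H at room temperature should give racemic 8-methoxy-3-(4-methoxyphenyl)-7-(propan-2-yloxy)-2,3-dihydro-4H-chromen-4-one F2. Dehydrogenation of F2 with DDQ in dioxane at reflux comes back to the route at 10.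

**Step 4.** The phenoxide may attack sulfur instead of C3. This sulfonyl transfer would return the enolate of 5 and consume phenol 3 as its aryl tosylate, and the methoxy group next to the phenoxide adds steric hindrance at carbon. The fallback replaces the sulfonate by an electrophile with no second electrophilic centre. It sets out from enol 5, which with oxalyl chloride and catalytic DMF in CH2Cl2 should give methyl (E)-3-chloro-2-(4-methoxyphenyl)prop-2-enoate F3 (either geometry serves). Addition–elimination of phenol 3 on F3 (K2CO3, catalytic DABCO, DMF) comes back to the route at 7.

**Step 5.** Hydroxide may add to C3 of the vinylogous carbonate and expel the phenoxide of 3, the reverse of step 4, instead of attacking the ester carbonyl. The fallback omits the free acid. It sets out from ester 7, which is heated directly in P2O5–MeSO3H. The protonated β-aryloxyacrylic ester then serves as the acylating agent with loss of methanol, as in the Simonis chromone closure, and the route is rejoined at 10. No new compound is made.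

**Step 7.** Dealkylation may go too far. Once boron is bound to O7 it can chelate to the neighbouring O8 and assist loss of the 8-O-methyl group. Binding of BCl3 to the pyranone carbonyl may also slow the wanted cleavage and tempt a higher temperature. The fallback dispenses with the O7 protecting group. It sets out from diol 1 (in excess) and tosylate 6, which under the conditions of step 4 should give methyl (E)-3-(3-hydroxy-2-methoxyphenoxy)-2-(4-methoxyphenyl)prop-2-enoate F4. Saponification as in step 5 should give (E)-3-(3-hydroxy-2-methoxyphenoxy)-2-(4-methoxyphenyl)prop-2-enoic acid F5. Closure of F5 in P2O5–MeSO3H with the para-hydroxyl free comes back to the route at 11. This is not the first choice because the free phenol can be O-acylated by a second molecule of the activated acid.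

## Further compounds

F1 | step 6 | rac-3-[2-methoxy-3-(propan-2-yloxy)phenoxy]-2-(4-methoxyphenyl)propanoic acid | COc1ccc(C(COc2cccc(OC(C)C)c2OC)C(=O)O)cc1
F2 | step 6 | rac-8-methoxy-3-(4-methoxyphenyl)-7-(propan-2-yloxy)-2,3-dihydro-4H-chromen-4-one | COc1ccc(C2COc3c(OC)c(OC(C)C)ccc3C2=O)cc1
F3 | step 4 | methyl (E)-3-chloro-2-(4-methoxyphenyl)prop-2-enoate | COC(=O)/C(=C/Cl)c1ccc(OC)cc1
F0 | step 5 | none | none
F4 | step 7 | methyl (E)-3-(3-hydroxy-2-methoxyphenoxy)-2-(4-methoxyphenyl)prop-2-enoate | COC(=O)/C(=C/Oc1cccc(O)c1OC)c1ccc(OC)cc1
F5 | step 7 | (E)-3-(3-hydroxy-2-methoxyphenoxy)-2-(4-methoxyphenyl)prop-2-enoic acid | OC(=O)/C(=C/Oc1cccc(O)c1OC)c1ccc(OC)cc1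
A1 | alternative 1 | rac-7-(benzyloxy)-8-methoxy-3-(4-methoxyphenyl)-2,3-dihydro-4H-chromen-4-one | COc1ccc(C2COc3c(OC)c(OCc4ccccc4)ccc3C2=O)cc1
A2 | alternative 1 | 3-(benzyloxy)-6-iodo-2-methoxyphenol | COc1c(O)c(I)ccc1OCc1ccccc1
A3 | alternative 1 | [1-(4-methoxyphenyl)ethenyl]boronic acid | C=C(B(O)O)c1ccc(OC)cc1
A4 | alternative 2 | 7-(benzyloxy)-8-methoxy-3-(4-methoxyphenyl)-5,6-dihydro-4H-chromen-4-one | COc1ccc(C2=COC3=C(C2=O)CCC(OCc2ccccc2)=C3OC)cc1
A5 | alternative 2 | 3-(benzyloxy)-2-methoxycyclohex-2-en-1-one | COC1=C(OCc2ccccc2)CCCC1=O
A6 | alternative 2 | (E)-N,3-dimethoxy-2-(4-methoxyphenyl)-N-methylprop-2-enamide | CO/C=C(/C(=O)N(C)OC)c1ccc(OC)cc1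
A7 | alternative 3 | 7-(benzyloxy)-8-methoxy-3-(4-methoxyphenyl)-4H-chromen-4-one | COc1ccc(-c2coc3c(OC)c(OCc4ccccc4)ccc3c2=O)cc1
A8 | alternative 3 | (E)-1-[4-(benzyloxy)-2-hydroxy-3-methoxyphenyl]-3-(4-methoxyphenyl)prop-2-en-1-one | COc1ccc(/C=C/C(=O)c2ccc(OCc3ccccc3)c(OC)c2O)cc1
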